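**Plan**

- Retrosynthesis cuts, in this order: the N–CH2 bond of the piperidine; the lactone C–O bond; the bond between the N-bearing quaternary carbon and the ketone carbon of the pyrrolidinone; the bond between the propanoate-bearing quaternary carbon and the cyclopentene (seven-membered ring); the bond between the CH2OH-bearing quaternary carbon and its CH(CH2N) neighbour.
- Forward: a cyclopentenyl triflate acid and a cyclopentenol are joined as an ester. Ireland–Claisen rearrangement, oxidation to the cyclopentanone, Pd α-alkenylation (seven-membered ring) and Michael addition give the 5-7-5 carbocycle. An N-linked 3-methylazetidin-2-one is then expanded to the pyrrolidin-3-one, and the lactone, the piperidine and deprotection follow.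
- Enabling feature: in the pyrrolidinone ring the nitrogen and the ketone carbon are both bonded to one quaternary carbon, which also carries the lactone CH–O carbon of the cyclopentane. With that CH–O carbon at the ketone level, the quaternary carbon is an enolate carbon next to nitrogen. A strained four-membered N-acyl ring (N, CH2, CHMe, C=O) can therefore pass its acyl carbon from N to this carbon and grow into the five-membered ring while the quaternary centre is made.
- Stereochemistry: RAMP alkylation (cyclopentene CH); CBS reduction relayed through the Claisen chair (CH2OH-bearing quaternary carbon and adjacent CH); substrate control (cis 5/7 fusion, N-bearing quaternary carbon, lactone carbinol, piperidine closure); thermodynamic control (methyl-bearing carbon).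

Key step: step 18

Remark: the methyl-bearing carbon α to the ring ketone is assumed to be the more stable epimer in the target; it is therefore set by equilibration, and racemic 3-methylazetidin-2-one suffices.

Step 1
Reactants: 1 cyclopentanone; 2 RAMP
Product: 3 cyclopentanone RAMP hydrazone
Conditions: neat, 60 °C; then 4 Å molecular sieves
Reagents that add atoms: none
Why: Condensation of a ketone with a 1,1-disubstituted hydrazine (hydrazone formation) should install the chiral auxiliary cleanly.

Step 2
Reactants: 3 cyclopentanone RAMP hydrazone; 4 tert-butyl 4-bromobutanoate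
Product: 5 α-alkylated RAMP hydrazone
Conditions: LDA, THF, 0 °C; then 4, −100 °C → rt
Reagents that add atoms: none
Why: RAMP-hydrazone alkylation, in which the chelated lithium azaenolate is alkylated by the primary bromide on the face fixed by the methoxymethyl group, should set the cyclopentane stereocentre that later sits between the seven-membered ring and the cyclopentene.

Step 3
Reactants: 5 α-alkylated RAMP hydrazone
Product: 6 tert-butyl (R)-4-(2-oxocyclopentyl)butanoate
Conditions: sat. aq. oxalic acid, Et2O, rt
Reagents that add atoms: water, O
Why: Two-phase acidic hydrazone hydrolysis should free the α-substituted ketone without epimerisation and leave the tert-butyl ester intact.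

Step 4
Reactants: 6 tert-butyl (R)-4-(2-oxocyclopentyl)butanoate
Product: 7 cyclopentenyl triflate tert-butyl ester
Conditions: LDA, THF, −78 °C; then PhNTf2, −78 → 0 °C
Reagents that add atoms: N-phenylbis(trifluoromethanesulfonimide), O=S(=O)(N(c1ccccc1)S(=O)(=O)C(F)(F)F)C(F)(F)F
Why: Kinetic deprotonation at the unsubstituted α-CH2 and O-triflation (enol triflate formation) should fix the position of the future trisubstituted ring alkene and leave the stereocentre untouched.

Step 5
Reactants: 7 cyclopentenyl triflate tert-butyl ester
Product: 8 cyclopentenyl triflate acid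
Conditions: TFA, CH2Cl2, 0 °C → rt
Reagents that add atoms: none
Why: Acidolysis of the tert-butyl ester with loss of isobutene should liberate the acid, the enol triflate being stable to TFA.

Step 6
Reactants: 9 3-ethoxycyclopent-2-en-1-one; 10 tributyl[(methoxymethoxy)methyl]stannane
Product: 12 3-[(methoxymethoxy)methyl]cyclopent-2-en-1-one, via lithium alkoxide adduct 11 (not isolated)
Conditions: 10, n-BuLi, THF, −78 °C; then 9, −78 → 0 °C; 1 M HCl, 0 °C
Reagents that add atoms: water, O
Why: In this Stork–Danheiser sequence tin–lithium exchange gives the alkoxymethyllithium, which adds 1,2 to the vinylogous ester, and acidic work-up transposes the carbonyl to give the 3-substituted enone.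

Step 7
Reactants: 12 3-[(methoxymethoxy)methyl]cyclopent-2-en-1-one
Product: 13 (S)-3-[(methoxymethoxy)methyl]cyclopent-2-en-1-ol
Conditions: (R)-Me-CBS (10 mol%), BH3·SMe2, THF, −30 °C
Reagents that add atoms: none
Why: CBS (oxazaborolidine-catalysed) 1,2-reduction of the enone should give the (S)-carbinol, whose only task is to relay chirality in step 9.

Step 8
Reactants: 8 cyclopentenyl triflate acid; 13 (S)-3-[(methoxymethoxy)methyl]cyclopent-2-en-1-ol
Product: 14 allylic ester
Conditions: DCC, DMAP (cat.), CH2Cl2, 0 °C → rt
Reagents that add atoms: none
Why: Steglich esterification should join the two enantioenriched fragments under neutral conditions.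

Step 9
Reactants: 14 allylic ester
Product: 17 Claisen acid, via silyl ketene acetal 15 (not isolated), via trimethylsilyl ester 16 (not isolated)
Conditions: LDA, TMSCl, THF, −78 → 60 °C; then 1 M HCl, 0 °C
Reagents that add atoms: none
Why: In the Ireland–Claisen rearrangement the (E)-silyl ketene acetal formed in THF should rearrange suprafacially through a chair transition state, so that the C–O stereocentre is traded for the CH2OMOM-bearing quaternary carbon and the ketene acetal geometry sets the adjacent CH(CO2H) centre (the THF/HMPA geometry is at hand should the boat pathway prevail).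

Step 10
Reactants: 17 Claisen acid
Product: 18 diol
Conditions: BH3·THF, 0 °C → rt; then H2O2, aq. NaOAc, 0 °C
Reagents that add atoms: hydrogen peroxide, OO
Why: Borane should reduce the acid to the primary alcohol and hydroborate the disubstituted ring alkene at the carbon remote from the quaternary centre (hydroboration–oxidation), while the electron-poor enol triflate is spared and the carbinol configuration is of no consequence.

Step 11
Reactants: 18 diol
Product: 19 mono-TBS ether
Conditions: TBSCl (1.05 equiv), imidazole, CH2Cl2, 0 °C
Reagents that add atoms: tert-butyldimethylsilyl chloride, CC(C)(C)[Si](C)(C)Cl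
Why: Silylation should be selective for the primary alcohol over the hindered secondary one.

Step 12
Reactants: 19 mono-TBS ether
Product: 20 keto triflate
Conditions: Dess–Martin periodinane, CH2Cl2, 0 °C → rt
Reagents that add atoms: none
Why: Dess–Martin oxidation should give the cyclopentanone under neutral conditions that leave the MOM and TBS ethers and the enol triflate untouched.

Step 13
Reactants: 20 keto triflate
Product: 21 tricyclic ketone
Conditions: Pd2(dba)3 (5 mol%), XPhos (12 mol%), KOt-Bu (2.2 equiv), THF, 60 °C; AcOH, −78 °C
Reagents that add atoms: none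
Why: Intramolecular Pd-catalysed α-alkenylation of the ketone enolate by the alkenyl triflate should close the seven-membered ring at the α-CH2 next to the quaternary carbon, because coupling at the other α-position would need a bridged eight-membered ring, and the new epimerisable CH is consumed in step 14.

Step 14
Reactants: 21 tricyclic ketone; 22 tert-butyl acrylate
Product: 23 keto tert-butyl ester
Conditions: KOt-Bu (0.2 equiv), t-BuOH/THF, 0 °C
Reagents that add atoms: none
Why: Michael addition of the thermodynamic dienolate (α-carbon flanked by ketone and ring alkene) should occur at the α-carbon from the face opposite the ring branch that carries the CH2OTBS arm, giving the second quaternary carbon with cis 5/7 fusion and the propanoate chain syn to CH2OMOM.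

Step 15
Reactants: 23 keto tert-butyl ester
Product: 25 α-bromo ketone, via TMS enol ether 24 (not isolated)
Conditions: LiHMDS, TMSCl, THF, −78 °C; then NBS, −78 → 0 °C
Reagents that add atoms: N-bromosuccinimide, O=C1CCC(=O)N1Br
Why: Silyl enol ether formation at the only enolisable α-position followed by bromination with NBS should give the α-bromo ketone without touching the ring alkene, the bromide configuration being irrelevant.

Step 16
Reactants: 26 methyl 3-amino-2-methylpropanoate hydrochloride
Product: 29 3-methylazetidin-2-one, via N-silyl amino ester 27 (not isolated), via N-silyl lactam 28 (not isolated)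
Conditions: Et3N, TMSCl, Et2O, 0 °C; then t-BuMgCl, 0 °C → rt; aq. NH4Cl
Reagents that add atoms: none
Why: N-Silylation and Grignard-mediated cyclisation of the β-amino ester (4-exo-trig acyl substitution) is a standard entry to N–H azetidin-2-ones.

Step 17
Reactants: 25 α-bromo ketone; 29 3-methylazetidin-2-one
Product: 30 α-lactamyl ketone
Conditions: Cs2CO3, TBAI (10 mol%), MeCN, rt
Reagents that add atoms: none
Why: SN2 N-alkylation of the lactam by the α-halo ketone should proceed from the open lower face once iodide exchange (Finkelstein) and enolisation have interconverted the halide epimers, and the diastereomer mixture is carried on because both new stereocentres are erased in step 18.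

Step 18
Reactants: 30 α-lactamyl ketone
Product: 33 spiro pyrrolidinone TBS enol ether, via potassium enolate 31 (not isolated), via ring-expanded potassium enolate 32 (not isolated)
Conditions: KHMDS (1.2 equiv), 18-crown-6, THF, −78 °C → rt; then TBSCl, −78 → 0 °C
Reagents that add atoms: tert-butyldimethylsilyl chloride, CC(C)(C)[Si](C)(C)Cl
Why: Proposed new method: KHMDS forms the enolate of the cyclopentanone on the carbon that carries the lactam nitrogen (the only enolisable α-position), and this carbon attacks the strained N-acyl carbonyl in an aza-Chan-type 1,2-acyl shift from nitrogen to carbon (3-exo-trig addition to a 1-azabicyclo[2.1.0]pentane alkoxide, then N–C(O) cleavage), so that the azetidinone takes up the enolate carbon and becomes the pyrrolidin-3-one (ring expansion 4 → 5). The closest known reaction types are the Chan rearrangement of α-acyloxy ester enolates, the base-induced ring enlargement of N-benzylazetidin-2-ones to 2-arylpyrrolidin-3-ones and the Dieckmann condensation. Release of the azetidinone strain and the absence of an alkoxide leaving group should make formation of the non-enolisable 2-amino-1,3-diketone irreversible, and the amide anion set free is quenched by proton transfer from the methyl-bearing carbon to give the single ketone enolate that TBSCl traps on oxygen. The new N-bearing quaternary stereocentre is under substrate control, because the acyl group can reach the planar enolate only from the face opposite the endo CH2OTBS arm of the seven-membered ring, which leaves nitrogen on the face from which the piperidine is closed in step 21. The step needs C-acylation by the lactam in preference to Claisen attack on the side-chain ester or O-acyl transfer; the tert-butyl ester, the quaternary second α-carbon and the fact that only the C-acyl isomer is a thermodynamic sink should secure this, and all diastereomers of 30 converge on one product because both of their variable stereocentres become sp2.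

Step 19
Reactants: 33 spiro pyrrolidinone TBS enol ether
Product: 35 δ-lactone, via hydroxy ester 34 (not isolated)
Conditions: LiBH4, THF, 0 °C → rt; then KOt-Bu (0.2 equiv), rt
Reagents that add atoms: none
Why: Borohydride should reduce the only ketone from the face of the small N–H, opposite the bulky OTBS-bearing enol carbon, which places the alkoxide cis to the propanoate arm, and catalytic tert-butoxide then closes the δ-lactone (6-exo-trig transesterification), which also guards the β-oxygenated ketone array against retro-aldol cleavage once the ketone is unmasked.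

Step 20
Reactants: 35 δ-lactone
Product: 36 amino alcohol keto lactone
Conditions: TBAF (2.5 equiv), THF, 0 °C → rt
Reagents that add atoms: none
Why: Fluoride should cleave both the primary silyl ether and the silyl enol ether, unmasking the alcohol and the pyrrolidin-3-one.

Step 21
Reactants: 36 amino alcohol keto lactone
Product: 38 MOM ether of the target, via methyl epimer mixture 37 (not isolated)
Conditions: PPh3, CBr4, Et3N, CH2Cl2, 0 °C → rt; then DBU (0.5 equiv), rt
Reagents that add atoms: none
Why: Appel activation of the primary alcohol and N-alkylation by the secondary amine (6-exo-tet), possible only with nitrogen and the CH2 arm on the same face, should close the piperidine, and DBU then equilibrates the methyl-bearing carbon α to the ketone to the epimer with methyl away from the lactone-bearing bridge.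

Step 22
Reactants: 38 MOM ether of the target
Product: 39 CNP0180795.1
Conditions: Me2BBr, CH2Cl2, −78 °C; then aq. NaHCO3
Reagents that add atoms: none
Why: Dimethylboron bromide should cleave the MOM acetal at low temperature without affecting the lactone, the ketone, the amine or the trisubstituted alkene.

**Compound list**

1 | cyclopentanone | O=C1CCCC1 | starting material
2 | RAMP, (R)-1-amino-2-(methoxymethyl)pyrrolidine | COC[C@H]1CCCN1N | starting material
3 | cyclopentanone RAMP hydrazone | COC[C@H]1CCCN1N=C1CCCC1 | intermediate
4 | tert-butyl 4-bromobutanoate | CC(C)(C)OC(=O)CCCBr | starting material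
5 | α-alkylated RAMP hydrazone (ring stereocentre as drawn, C=N geometry not defined) | COC[C@H]1CCCN1N=C1CCC[C@@H]1CCCC(=O)OC(C)(C)C | intermediate
6 | tert-butyl (R)-4-(2-oxocyclopentyl)butanoate | O=C1CCC[C@@H]1CCCC(=O)OC(C)(C)C | intermediate
7 | tert-butyl (S)-4-[2-(trifluoromethylsulfonyloxy)cyclopent-2-en-1-yl]butanoate | CC(C)(C)OC(=O)CCC[C@H]1CCC=C1OS(=O)(=O)C(F)(F)F | intermediate
8 | (S)-4-[2-(trifluoromethylsulfonyloxy)cyclopent-2-en-1-yl]butanoic acid | OC(=O)CCC[C@H]1CCC=C1OS(=O)(=O)C(F)(F)F | intermediate
9 | 3-ethoxycyclopent-2-en-1-one | CCOC1=CC(=O)CC1 | starting material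
10 | tributyl[(methoxymethoxy)methyl]stannane | CCCC[Sn](CCCC)(CCCC)COCOC | starting material
11 | lithium 3-ethoxy-1-[(methoxymethoxy)methyl]cyclopent-2-en-1-olate (racemic 1,2-adduct, not isolated) | [Li+].CCOC1=CC([O-])(COCOC)CC1 | intermediate
12 | 3-[(methoxymethoxy)methyl]cyclopent-2-en-1-one | O=C1CCC(COCOC)=C1 | intermediate
13 | (S)-3-[(methoxymethoxy)methyl]cyclopent-2-en-1-ol | O[C@H]1CCC(COCOC)=C1 | intermediate
14 | allylic ester of acid 8 with alcohol 13 | O=C(CCC[C@H]1CCC=C1OS(=O)(=O)C(F)(F)F)O[C@H]1CCC(COCOC)=C1 | intermediate
15 | (E)-trimethylsilyl ketene acetal of 14 (not isolated) | C[Si](C)(C)O/C(O[C@H]1CCC(COCOC)=C1)=C/CC[C@H]1CCC=C1OS(=O)(=O)C(F)(F)F | intermediate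
16 | trimethylsilyl ester of acid 17 (not isolated) | C[Si](C)(C)OC(=O)[C@@H](CC[C@H]1CCC=C1OS(=O)(=O)C(F)(F)F)[C@]1(COCOC)CCC=C1 | intermediate
17 | Claisen acid: 2-{1-[(methoxymethoxy)methyl]cyclopent-2-en-1-yl}-4-[2-(triflyloxy)cyclopent-2-en-1-yl]butanoic acid, three stereocentres as drawn | OC(=O)[C@@H](CC[C@H]1CCC=C1OS(=O)(=O)C(F)(F)F)[C@]1(COCOC)CCC=C1 | intermediate
18 | diol: primary alcohol from the acid and 3-hydroxycyclopentyl ring (ring carbinol epimers) | OC[C@@H](CC[C@H]1CCC=C1OS(=O)(=O)C(F)(F)F)[C@]1(COCOC)CCC(O)C1 | intermediate
19 | mono-TBS ether of 18 (primary oxygen silylated) | CC(C)(C)[Si](C)(C)OC[C@@H](CC[C@H]1CCC=C1OS(=O)(=O)C(F)(F)F)[C@]1(COCOC)CCC(O)C1 | intermediate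
20 | keto triflate: 3,3-disubstituted cyclopentanone tethered to the cyclopentenyl triflate | CC(C)(C)[Si](C)(C)OC[C@@H](CC[C@H]1CCC=C1OS(=O)(=O)C(F)(F)F)[C@]1(COCOC)CCC(=O)C1 | intermediate
21 | tricyclic ketone: cyclopentanone fused to a cycloheptane fused to a cyclopentene, CH2OMOM on the quaternary carbon, CH2OTBS on the adjacent CH (α-CH epimers) | O=C1CC[C@@]2(COCOC)[C@@H](CO[Si](C)(C)C(C)(C)C)CC[C@H]3CCC=C3C12 | intermediate
22 | tert-butyl acrylate | C=CC(=O)OC(C)(C)C | starting material
23 | keto tert-butyl ester with both quaternary carbons, cis 5/7 fusion, propanoate syn to CH2OMOM | O=C1CC[C@@]2(COCOC)[C@@H](CO[Si](C)(C)C(C)(C)C)CC[C@H]3CCC=C3[C@@]12CCC(=O)OC(C)(C)C | intermediate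
24 | trimethylsilyl enol ether of 23 (not isolated) | C[Si](C)(C)OC1=CC[C@@]2(COCOC)[C@@H](CO[Si](C)(C)C(C)(C)C)CC[C@H]3CCC=C3[C@@]12CCC(=O)OC(C)(C)C | intermediate
25 | α-bromo ketone (bromide epimers) | O=C1C(Br)C[C@@]2(COCOC)[C@@H](CO[Si](C)(C)C(C)(C)C)CC[C@H]3CCC=C3[C@@]12CCC(=O)OC(C)(C)C | intermediate
26 | methyl 3-amino-2-methylpropanoate hydrochloride (racemic) | COC(=O)C(C)CN.Cl | starting material
27 | methyl 2-methyl-3-[(trimethylsilyl)amino]propanoate (not isolated) | COC(=O)C(C)CN[Si](C)(C)C | intermediate
28 | 3-methyl-1-(trimethylsilyl)azetidin-2-one (not isolated) | CC1CN([Si](C)(C)C)C1=O | intermediate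
29 | 3-methylazetidin-2-one (racemic) | CC1CNC1=O | intermediate
30 | α-lactamyl ketone: 3-methyl-2-oxoazetidin-1-yl group on the ketone α-carbon (mixture at that carbon and at the methyl carbon) | O=C1C(N4CC(C)C4=O)C[C@@]2(COCOC)[C@@H](CO[Si](C)(C)C(C)(C)C)CC[C@H]3CCC=C3[C@@]12CCC(=O)OC(C)(C)C | intermediate
31 | potassium enolate of 30 (not isolated) | [K+].[O-]C1=C(N4CC(C)C4=O)C[C@@]2(COCOC)[C@@H](CO[Si](C)(C)C(C)(C)C)CC[C@H]3CCC=C3[C@@]12CCC(=O)OC(C)(C)C | intermediate
32 | potassium enolate of the ring-expanded spiro 2-amino-1,3-diketone, N on the face of the CH2OTBS arm (not isolated) | O=C1[C@@]4(NCC(C)=C4[O-])C[C@@]2(COCOC)[C@@H](CO[Si](C)(C)C(C)(C)C)CC[C@H]3CCC=C3[C@@]12CCC(=O)OC(C)(C)C.[K+] | intermediate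
33 | spiro pyrrolidinone TBS enol ether (4-methyl-3-silyloxy-2,5-dihydropyrrole spiro-fused to the cyclopentanone) | O=C1[C@@]4(NCC(C)=C4O[Si](C)(C)C(C)(C)C)C[C@@]2(COCOC)[C@@H](CO[Si](C)(C)C(C)(C)C)CC[C@H]3CCC=C3[C@@]12CCC(=O)OC(C)(C)C | intermediate
34 | hydroxy tert-butyl ester, carbinol cis to the propanoate arm (not isolated) | O[C@@H]1[C@@]4(NCC(C)=C4O[Si](C)(C)C(C)(C)C)C[C@@]2(COCOC)[C@@H](CO[Si](C)(C)C(C)(C)C)CC[C@H]3CCC=C3[C@@]12CCC(=O)OC(C)(C)C | intermediate
35 | δ-lactone cis-fused to the cyclopentane, silyl groups retained | O5[C@@H]1[C@@]4(NCC(C)=C4O[Si](C)(C)C(C)(C)C)C[C@@]2(COCOC)[C@@H](CO[Si](C)(C)C(C)(C)C)CC[C@H]3CCC=C3[C@@]12CCC5=O | intermediate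
36 | amino alcohol keto lactone: free NH pyrrolidin-3-one (methyl epimers) and free CH2OH arm | O5[C@@H]1[C@@]4(NCC(C)C4=O)C[C@@]2(COCOC)[C@@H](CO)CC[C@H]3CCC=C3[C@@]12CCC5=O | intermediate
37 | MOM ether of the target as mixture of epimers at the methyl-bearing carbon (not isolated) | CC1CN2C[C@H]3CC[C@H]4CCC=C4[C@@]45CCC(=O)O[C@@H]4[C@@]2(C[C@@]35COCOC)C1=O | intermediate
38 | MOM ether of the target | C[C@@H]1CN2C[C@H]3CC[C@H]4CCC=C4[C@@]45CCC(=O)O[C@@H]4[C@@]2(C[C@@]35COCOC)C1=O | intermediate
39 | CNP0180795.1 | C[C@@H]1CN2C[C@H]3CC[C@H]4CCC=C4[C@@]45CCC(=O)O[C@@H]4[C@@]2(C[C@@]35CO)C1=O | target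

**Totals**

Total step count: 22. Longest linear sequence: 19 steps (steps 1–5, 8–15, 17–22).

**Steps most likely to fail**

1. Step 18 (proposed new method). The enolate carbon may fail to reach the lactam carbonyl through the strained three-membered transition state, so that O-acyl transfer, attack on the side-chain ester or simple recovery after protonation takes over. The fallback uses known chemistry and sets out from α-bromo ketone 25. N-Alkylation of methyl 3-amino-2-methylpropanoate (free base of 26, i-Pr2NEt, MeCN) gives the secondary amine β-amino ester F1. Dieckmann-type C-acylation of the ketone enolate by the methyl ester (KHMDS, THF, −78 °C, 5-exo-trig), with TBSCl trapping of the product enolate in the same flask, comes back to the route at 33.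

2. Step 17. Loss of HBr to the cyclopentenone and O-alkylation of the lactam may outrun substitution at the hindered secondary carbon. The fallback sets out from keto ester 23. Deacylative diazo transfer (LiHMDS, CF3CO2CH2CF3; then MsN3, Et3N) gives α-diazo ketone F2. Rh2(OAc)4-catalysed N–H insertion of lactam 29 into the derived carbenoid comes back to the route at 30.

3. Step 19. Hydride delivery may lack facial selectivity, which would leave the carbinol trans to the propanoate arm so that no lactone can form. The fallback sets out from 33 and corrects the centre thermodynamically. The epimeric hydroxy ester F3 is desilylated (TBAF, AcOH) to amino alcohol F4 and closed to the caged piperidine F5 under the Appel conditions of step 21. Catalytic KOt-Bu in t-BuOH/THF then opens the β-hydroxy ketone by retro-aldol reaction to keto aldehyde F6. The aldol re-closure is reversible, and only the epimer with the alkoxide cis to the ester is drained as the δ-lactone, while the methyl-bearing carbon equilibrates in the same flask. This comes back to the route at 38.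

Further compounds
F1 | step 18 | β-amino ester: methyl 2-methyl-3-aminopropanoate N-linked to the ketone α-carbon of the tricycle | O=C1C(NCC(C)C(=O)OC)C[C@@]2(COCOC)[C@@H](CO[Si](C)(C)C(C)(C)C)CC[C@H]3CCC=C3[C@@]12CCC(=O)OC(C)(C)C
F2 | step 17 | α-diazo ketone derived from 23 | O=C1C(=[N+]=[N-])C[C@@]2(COCOC)[C@@H](CO[Si](C)(C)C(C)(C)C)CC[C@H]3CCC=C3[C@@]12CCC(=O)OC(C)(C)C
F3 | step 19 | carbinol epimer of hydroxy ester 34 | O[C@H]1[C@@]4(NCC(C)=C4O[Si](C)(C)C(C)(C)C)C[C@@]2(COCOC)[C@@H](CO[Si](C)(C)C(C)(C)C)CC[C@H]3CCC=C3[C@@]12CCC(=O)OC(C)(C)C
F4 | step 19 | desilylated amino alcohol with free epimeric carbinol and tert-butyl ester | O[C@H]1[C@@]4(NCC(C)C4=O)C[C@@]2(COCOC)[C@@H](CO)CC[C@H]3CCC=C3[C@@]12CCC(=O)OC(C)(C)C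
F5 | step 19 | caged piperidine with epimeric carbinol and tert-butyl ester | O[C@H]1[C@]46C[C@@]2(COCOC)[C@@H](CN4CC(C)C6=O)CC[C@H]3CCC=C3[C@@]12CCC(=O)OC(C)(C)C
F6 | step 19 | keto aldehyde from retro-aldol opening of the cyclopentane (indolizidinone with neopentyl aldehyde, not isolated) | O=C[C@]1(CCC(=O)OC(C)(C)C)C2=CCC[C@@H]2CC[C@@H]2CN3CC(C)C(=O)C3C[C@]12COCOC
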